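**Plan**
Ring labels: A is the aryl group on C2 of the dihydrobenzofuran, B its benzo ring, C the phenol ring carrying the 1,3-diol chain, and D the aryl group on the open-chain carbinol carbon.
Enabling feature: ring A–C2H(O)–C3H(CH2OH)–ring B and ring D–CH(OH)–CH(CH2OH)–ring C are two copies of one 1,2-diarylpropane-1,3-diol unit, each bonded ortho to the oxygen of a 5-substituted guaiacyl ring. Both CH(CH2OH) carbons are S, and C2 (R) is the S carbinol carbon after its oxygen has been displaced by the ring B phenol.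
Cuts, in order: O1–C2 of the dihydrobenzofuran; then C2–C3 together with the carbinol carbon–CH(ring C) bond (two aldol cuts that release rings A and D as protected vanillin); then the C3–benzyl and C4–benzyl bonds of the lactone.
Forward order: vanillin gives 5-allylvanillin and from it two benzylic bromides. The lactone ring is closed first on the ring B piece and ring C is joined by alkylation. Both allyl groups then become N-arylacetyl imides, the double aldol joins rings A and D, and the dihydrofuran ring closes last.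
Stereochemistry: (S)-4-benzyl-2-oxazolidinone sets lactone C4 (alkylation of a succinate imide) and C4 steers C3 (trans alkylation). Two more copies of the same auxiliary set the four aldol centres (anti), and a Mitsunobu closure inverts one of them.

Key step: step 18

Assumption: the anti and facial preference known for magnesium-catalysed aldol additions of N-propionyl oxazolidinones is taken to hold for N-arylacetyl imides, with the aryl group occupying the place of methyl on the Z-enolate.
Abbreviations: TBS = tert-butyldimethylsilyl; Bn = benzyl; Xc = (4S)-4-benzyl-2-oxo-1,3-oxazolidin-3-yl; PivCl = pivaloyl chloride; DIAD = diisopropyl azodicarboxylate; DMPU = N,N'-dimethylpropyleneurea; TFA = trifluoroacetic acid.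

Step 1
Reactants: 1 vanillin; 2 allyl bromide
Product: 3 4-allyloxy-3-methoxybenzaldehyde
Conditions: K2CO3, acetone, reflux
Reagents that add atoms: none
Why: Williamson ether synthesis: the carbonate-generated phenoxide of 1 displaces bromide from the allylic halide by SN2 and the aldehyde is inert to these conditions.

Step 2
Reactants: 3 4-allyloxy-3-methoxybenzaldehyde
Product: 4 5-allylvanillin (3-allyl-4-hydroxy-5-methoxybenzaldehyde)
Conditions: neat, N2, 200 °C
Reagents that add atoms: none
Why: Aromatic Claisen rearrangement: the concerted [3,3]-shift can deliver the allyl group only to C5, the one free ortho position, and enolisation of the dienone restores the phenol.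

Step 3
Reactants: 4 5-allylvanillin
Product: 5 3-allyl-4-benzyloxy-5-methoxybenzaldehyde
Conditions: BnBr, K2CO3, DMF, 60 °C
Reagents that add atoms: benzyl bromide, BrCc1ccccc1
Why: Williamson ether synthesis; benzyl is reserved for the ring B oxygen so that later this phenol alone can be freed by hydrogenolysis.

Step 4
Reactants: 5 3-allyl-4-benzyloxy-5-methoxybenzaldehyde
Product: 6 (3-allyl-4-benzyloxy-5-methoxyphenyl)methanol
Conditions: NaBH4, MeOH, 0 °C
Reagents that add atoms: none
Why: Borohydride reduction of an aromatic aldehyde, which leaves the terminal alkene and both ethers untouched.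

Step 5
Reactants: 6 (3-allyl-4-benzyloxy-5-methoxyphenyl)methanol
Product: 7 3-allyl-4-benzyloxy-5-methoxybenzyl bromide (ring B bromide)
Conditions: PBr3, Et2O, 0 °C
Reagents that add atoms: phosphorus tribromide, BrP(Br)Br
Why: Bromination of a benzylic alcohol through its phosphite ester (SN2 by bromide) is fast at 0 °C for an electron-rich benzylic position, and the bromide is used without chromatography.

Step 6
Reactants: 4 5-allylvanillin
Product: 8 3-allyl-4-(tert-butyldimethylsilyloxy)-5-methoxybenzaldehyde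
Conditions: TBSCl, imidazole, DMF, rt
Reagents that add atoms: tert-butyldimethylsilyl chloride, CC(C)(C)[Si](C)(C)Cl
Why: Imidazole-promoted silylation of a phenol; the silyl ether marks the ring C oxygen as one that is unmasked only in the last step.

Step 7
Reactants: 8 3-allyl-4-(tert-butyldimethylsilyloxy)-5-methoxybenzaldehyde
Product: 9 [3-allyl-4-(tert-butyldimethylsilyloxy)-5-methoxyphenyl]methanol
Conditions: NaBH4, THF–EtOH, 0 °C
Reagents that add atoms: none
Why: Borohydride reduction of an aromatic aldehyde, short and cold enough that the aryl silyl ether should survive.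

Step 8
Reactants: 9 [3-allyl-4-(tert-butyldimethylsilyloxy)-5-methoxyphenyl]methanol
Product: 10 3-allyl-4-(tert-butyldimethylsilyloxy)-5-methoxybenzyl bromide (ring C bromide)
Conditions: PBr3, Et2O, 0 °C
Reagents that add atoms: phosphorus tribromide, BrP(Br)Br
Why: The same phosphite-mediated SN2 bromination as in step 5, which acid-stable aryl silyl ethers tolerate.

Step 9
Reactants: 11 mono-tert-butyl succinate; 12 (S)-4-benzyl-2-oxazolidinone
Product: 14 tert-butyl 4-[(4S)-4-benzyl-2-oxo-1,3-oxazolidin-3-yl]-4-oxobutanoate, via pivalic mixed anhydride 13 (not isolated)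
Conditions: PivCl, Et3N, THF, −20 °C; then LiCl, 12, −20 °C to rt
Reagents that add atoms: pivaloyl chloride, CC(C)(C)C(=O)Cl (its atoms are held only in 13)
Why: N-acylation of an oxazolidinone by the mixed anhydride method: LiCl and Et3N make the carbamate nitrogen nucleophilic enough to attack the unhindered carbonyl group of 13, the pivaloyl carbonyl group being shielded.

Step 10
Reactants: 14 succinate imide; 7 ring B bromide
Product: 15 tert-butyl (3S)-3-(3-allyl-4-benzyloxy-5-methoxybenzyl)-4-[(4S)-4-benzyl-2-oxo-1,3-oxazolidin-3-yl]-4-oxobutanoate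
Conditions: NaN(SiMe3)2, THF, −78 °C; then 7, −78 to −30 °C
Reagents that add atoms: none
Why: Evans asymmetric alkylation: only the more acidic imide α-CH2 is deprotonated, both imide carbonyl groups chelate the sodium Z-enolate, and the benzylic bromide enters opposite the 4-benzyl group, which with CH2CO2t-Bu as the resident chain gives the 3S centre (future lactone C4).

Step 11
Reactants: 15 alkylated imide
Product: 16 tert-butyl (3S)-3-(3-allyl-4-benzyloxy-5-methoxybenzyl)-4-hydroxybutanoate
Conditions: NaBH4, THF–H2O (4:1), 0 °C to rt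
Reagents that add atoms: none
Why: Reductive removal of the auxiliary with NaBH4 in aqueous THF: the activated exocyclic imide carbonyl group is reduced to CH2OH, the tert-butyl ester is inert, and the stereocentre is carried through unchanged.

Step 12
Reactants: 16 hydroxy ester
Product: 17 (4S)-4-(3-allyl-4-benzyloxy-5-methoxybenzyl)oxolan-2-one
Conditions: p-TsOH·H2O (cat.), toluene, 60 °C
Reagents that add atoms: none
Why: Acid-catalysed lactonisation (intramolecular transesterification, 5-exo-trig) is driven by five-membered ring formation and loss of tert-butanol and does not touch the stereocentre.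

Step 13
Reactants: 17 β-benzyl lactone; 10 ring C bromide
Product: 18 (3S,4S)-3-[3-allyl-4-(tert-butyldimethylsilyloxy)-5-methoxybenzyl]-4-(3-allyl-4-benzyloxy-5-methoxybenzyl)oxolan-2-one (trans)
Conditions: LiN(SiMe3)2, THF, −78 °C; then 10, DMPU, −78 to −40 °C
Reagents that add atoms: none
Why: Substrate-controlled alkylation of a β-substituted γ-butyrolactone enolate, the standard entry to trans-dibenzylbutyrolactone lignans: bromide 10 approaches the planar enolate anti to the C4 benzyl group and sets C3 as S.

Step 14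
Reactants: 18 trans bis-allyl lactone
Product: 20 bis(arylacetaldehyde) in which each allyl group of 18 has become CH2CHO, via bis-diol 19 (not isolated)
Conditions: OsO4 (cat.), NaIO4, 2,6-lutidine, dioxane–H2O (3:1), rt
Reagents that add atoms: sodium periodate, [Na+].[O-]I(=O)(=O)=O; water, O
Why: Lemieux–Johnson oxidation: OsO4 dihydroxylates only the two terminal alkenes and NaIO4 cleaves the glycols as they form, so the electron-rich arenes that ozone or RuO4 would attack are spared.

Step 15
Reactants: 20 bis(arylacetaldehyde)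
Product: 21 bis(arylacetic acid) in which each CH2CHO has become CH2CO2H
Conditions: NaClO2, NaH2PO4, 2-methyl-2-butene, t-BuOH–H2O, rt
Reagents that add atoms: sodium chlorite, [Na+].[O-]Cl=O
Why: Pinnick oxidation: chlorous acid converts the enolisable aldehydes into acids under buffered conditions without epimerising the lactone, and 2-methyl-2-butene traps the hypochlorous acid that would chlorinate the arenes.

Step 16
Reactants: 21 bis(arylacetic acid); 12 (S)-4-benzyl-2-oxazolidinone (two equivalents)
Product: 23 bis(N-arylacetyl oxazolidinone) in which each CH2CO2H has become CH2C(=O)Xc (ring B OBn; ring C OTBS), via bis(pivalic mixed anhydride) 22 (not isolated)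
Conditions: PivCl, Et3N, THF, −20 °C; then LiCl, 12 (2.2 equiv), −20 °C to rt
Reagents that add atoms: pivaloyl chloride, CC(C)(C)C(=O)Cl (its atoms are held only in 22)
Why: Twofold N-acylation by the mixed anhydride method as in step 9, in a weakly basic medium that leaves the lactone and the aryl silyl ether intact.

Step 17
Reactants: 1 vanillin
Product: 24 4-(tert-butyldimethylsilyloxy)-3-methoxybenzaldehyde
Conditions: TBSCl, imidazole, CH2Cl2, rt
Reagents that add atoms: tert-butyldimethylsilyl chloride, CC(C)(C)[Si](C)(C)Cl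
Why: Imidazole-promoted silylation of a phenol gives a non-enolisable aldehyde whose protecting group leaves together with the others in the final fluoride step.

Step 18
Reactants: 23 bis(N-arylacetyl oxazolidinone); 24 4-(tert-butyldimethylsilyloxy)-3-methoxybenzaldehyde (two equivalents react)
Product: 26 bis anti aldol adduct in which each CH2C(=O)Xc has become (2R,3S)-CH[C(=O)Xc]–CH(OH)–[4-(TBSO)-3-methoxyphenyl], via bis(trimethylsilyl ether) 25 (not isolated)
Conditions: MgCl2 (20 mol % per imide), Et3N, Me3SiCl, 24 (2.5 equiv), EtOAc, 23 °C; then TFA (cat.), MeOH, rt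
Reagents that add atoms: chlorotrimethylsilane, C[Si](C)(C)Cl (its atoms are held only in 25)
Why: Magnesium binds both carbonyl oxygens of each imide, which lets Et3N remove a benzylic α-proton to give a chelated Z-enolate; the aldehyde coordinates to the same metal and is attacked through a boat-like arrangement, and Me3SiCl caps the magnesium aldolate, which shuts off retro-aldol and hands MgCl2 back to the cycle. The closest known reaction is the magnesium halide-catalysed direct anti aldol addition of N-acyl oxazolidinones to non-enolisable aromatic aldehydes, run here at both ends of one molecule. No ring is closed; the two bonds made are the future C2–C3 bond of the dihydrobenzofuran and the carbinol carbon–CH(ring C) bond of the open chain. Each α-carbon (2R) is fixed by the 4-benzyl group of its own auxiliary, which covers one face of the chelated enolate, and each carbinol carbon (3S) by the anti topology of the boat, so the remote lactone centres play no part and one auxiliary antipode serves both arms. The step needs site selectivity against the lactone α-hydrogen; this is secured because only the imides offer two-point binding to magnesium and a benzylic, much more acidic C–H, while 24 has no α-hydrogen. The adducts should resist epimerisation because allylic 1,3-strain holds the remaining α-hydrogen of a branched imide out of alignment with the carbonyl group, and brief acidic methanolysis then removes only the two Me3Si ethers.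

Step 19
Reactants: 26 bis anti aldol adduct
Product: 27 tetraol in which each C(=O)Xc has become CH2OH (both arms (1S,2S)-1,2-diarylpropane-1,3-diols)
Conditions: NaBH4, THF–H2O (4:1), 0 °C
Reagents that add atoms: none
Why: Reductive cleavage of N-acyl oxazolidinones with NaBH4 in aqueous THF: the imide carbonyl groups are far more electrophilic than the γ-lactone, which NaBH4 leaves alone at 0 °C, and the former α-carbons keep their geometry, their descriptor changing from R to S only because CH2OH ranks below the carbinol carbon.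

Step 20
Reactants: 27 tetraol
Product: 28 bis(primary TBS ether) of 27 carrying two free secondary benzylic alcohols
Conditions: TBSCl (2.2 equiv), imidazole, CH2Cl2–DMF, 0 °C
Reagents that add atoms: tert-butyldimethylsilyl chloride, CC(C)(C)[Si](C)(C)Cl
Why: Sterically controlled silylation: the two primary alcohols react much faster than the flanked secondary benzylic alcohols, and any aryl silyl ether loosened in step 19 is put back at the same time.

Step 21
Reactants: 28 bis(primary TBS ether)
Product: 29 ring B phenol (28 without its benzyl group)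
Conditions: H2 (1 atm), Pd/C (10 wt %), EtOAc, rt
Reagents that add atoms: none
Why: Catalytic hydrogenolysis of the only benzyl ether in the molecule; in neutral EtOAc an aryl benzyl ether is cleaved well before benzylic alcohols, and silyl ethers and lactone are inert.

Step 22
Reactants: 29 ring B phenol
Product: 30 penta-TBS ether of the target containing the (2R,3S)-trans-2,3-dihydrobenzofuran
Conditions: PPh3, DIAD, THF (0.01 M), 0 °C to rt
Reagents that add atoms: none
Why: Intramolecular Mitsunobu etherification (5-exo-tet): the phenol, the only acidic pronucleophile, lies within reach of the ring B arm carbinol alone, so that oxyphosphonium ion is displaced by SN2 with inversion (S to R at C2) to give the trans ring, while phosphonium held reversibly on the ring C carbinol finds no nucleophile and returns the alcohol with retention on work-up.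

Step 23
Reactants: 30 penta-TBS ether
Product: 31 CNP0186558.3 (target)
Conditions: Bu4NF, AcOH, THF, 0 °C to rt
Reagents that add atoms: none
Why: Fluoride-mediated desilylation: formation of the strong Si–F bond drives cleavage of all five silyl ethers, and the AcOH buffer keeps the medium mild enough that the lactone, the trans centres and the p-hydroxybenzylic alcohol are not disturbed.

**Compound list**
1 | vanillin (4-hydroxy-3-methoxybenzaldehyde) | COc1cc(C=O)ccc1O | starting material
2 | allyl bromide | C=CCBr | starting material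
3 | 4-allyloxy-3-methoxybenzaldehyde | COc1cc(C=O)ccc1OCC=C | intermediate
4 | 5-allylvanillin (3-allyl-4-hydroxy-5-methoxybenzaldehyde) | COc1cc(C=O)cc(CC=C)c1O | intermediate
5 | 3-allyl-4-benzyloxy-5-methoxybenzaldehyde | COc1cc(C=O)cc(CC=C)c1OCc1ccccc1 | intermediate
6 | (3-allyl-4-benzyloxy-5-methoxyphenyl)methanol | COc1cc(CO)cc(CC=C)c1OCc1ccccc1 | intermediate
7 | 3-allyl-4-benzyloxy-5-methoxybenzyl bromide (ring B bromide) | COc1cc(CBr)cc(CC=C)c1OCc1ccccc1 | intermediate
8 | 3-allyl-4-(tert-butyldimethylsilyloxy)-5-methoxybenzaldehyde | COc1cc(C=O)cc(CC=C)c1O[Si](C)(C)C(C)(C)C | intermediate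
9 | [3-allyl-4-(tert-butyldimethylsilyloxy)-5-methoxyphenyl]methanol | COc1cc(CO)cc(CC=C)c1O[Si](C)(C)C(C)(C)C | intermediate
10 | 3-allyl-4-(tert-butyldimethylsilyloxy)-5-methoxybenzyl bromide (ring C bromide) | COc1cc(CBr)cc(CC=C)c1O[Si](C)(C)C(C)(C)C | intermediate
11 | mono-tert-butyl succinate (4-tert-butoxy-4-oxobutanoic acid) | CC(C)(C)OC(=O)CCC(=O)O | starting material
12 | (S)-4-benzyl-2-oxazolidinone | O=C1N[C@@H](Cc2ccccc2)CO1 | starting material
13 | mixed anhydride of 11 and pivalic acid | CC(C)(C)OC(=O)CCC(=O)OC(=O)C(C)(C)C | intermediate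
14 | tert-butyl 4-[(4S)-4-benzyl-2-oxo-1,3-oxazolidin-3-yl]-4-oxobutanoate | CC(C)(C)OC(=O)CCC(=O)N1[C@@H](Cc2ccccc2)COC1=O | intermediate
15 | tert-butyl (3S)-3-(3-allyl-4-benzyloxy-5-methoxybenzyl)-4-[(4S)-4-benzyl-2-oxo-1,3-oxazolidin-3-yl]-4-oxobutanoate | CC(C)(C)OC(=O)C[C@H](Cc1cc(OC)c(OCc2ccccc2)c(CC=C)c1)C(=O)N1[C@@H](Cc2ccccc2)COC1=O | intermediate
16 | tert-butyl (3S)-3-(3-allyl-4-benzyloxy-5-methoxybenzyl)-4-hydroxybutanoate | CC(C)(C)OC(=O)C[C@H](Cc1cc(OC)c(OCc2ccccc2)c(CC=C)c1)CO | intermediate
17 | (4S)-4-(3-allyl-4-benzyloxy-5-methoxybenzyl)oxolan-2-one | O=C1C[C@H](Cc2cc(OC)c(OCc3ccccc3)c(CC=C)c2)CO1 | intermediate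
18 | (3S,4S)-3-[3-allyl-4-(TBSO)-5-methoxybenzyl]-4-(3-allyl-4-benzyloxy-5-methoxybenzyl)oxolan-2-one, trans | C=CCc1cc(C[C@@H]2C(=O)OC[C@H]2Cc2cc(OC)c(OCc3ccccc3)c(CC=C)c2)cc(OC)c1O[Si](C)(C)C(C)(C)C | intermediate
19 | bis-diol: 18 with each CH2CH=CH2 turned into CH2CH(OH)CH2OH (mixture at the two new carbinol carbons) | OCC(O)Cc1cc(C[C@@H]2C(=O)OC[C@H]2Cc2cc(OC)c(OCc3ccccc3)c(CC(O)CO)c2)cc(OC)c1O[Si](C)(C)C(C)(C)C | intermediate
20 | bis(arylacetaldehyde): (3S,4S)-lactone with CH2CHO on ring B and on ring C | O=CCc1cc(C[C@@H]2C(=O)OC[C@H]2Cc2cc(OC)c(OCc3ccccc3)c(CC=O)c2)cc(OC)c1O[Si](C)(C)C(C)(C)C | intermediate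
21 | bis(arylacetic acid): (3S,4S)-lactone with CH2CO2H on ring B and on ring C | OC(=O)Cc1cc(C[C@@H]2C(=O)OC[C@H]2Cc2cc(OC)c(OCc3ccccc3)c(CC(=O)O)c2)cc(OC)c1O[Si](C)(C)C(C)(C)C | intermediate
22 | bis(pivalic mixed anhydride) of 21 | CC(C)(C)C(=O)OC(=O)Cc1cc(C[C@@H]2C(=O)OC[C@H]2Cc2cc(OC)c(OCc3ccccc3)c(CC(=O)OC(=O)C(C)(C)C)c2)cc(OC)c1O[Si](C)(C)C(C)(C)C | intermediate
23 | bis(N-arylacetyl oxazolidinone): (3S,4S)-lactone with CH2C(=O)Xc on ring B (OBn) and on ring C (OTBS) | O=C1OC[C@H](Cc2ccccc2)N1C(=O)Cc1cc(C[C@@H]2C(=O)OC[C@H]2Cc2cc(OC)c(OCc3ccccc3)c(CC(=O)N3[C@@H](Cc4ccccc4)COC3=O)c2)cc(OC)c1O[Si](C)(C)C(C)(C)C | intermediate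
24 | 4-(tert-butyldimethylsilyloxy)-3-methoxybenzaldehyde | COc1cc(C=O)ccc1O[Si](C)(C)C(C)(C)C | intermediate
25 | bis(trimethylsilyl ether) of 26, both acyl chains 2R,3S | COc1cc([C@@H](O[Si](C)(C)C)[C@H](C(=O)N2[C@@H](Cc3ccccc3)COC2=O)c2cc(C[C@@H]3C(=O)OC[C@H]3Cc3cc(OC)c(OCc4ccccc4)c(c3)[C@@H](C(=O)N3[C@@H](Cc4ccccc4)COC3=O)[C@H](O[Si](C)(C)C)c3ccc(O[Si](C)(C)C(C)(C)C)c(OC)c3)cc(OC)c2O[Si](C)(C)C(C)(C)C)ccc1O[Si](C)(C)C(C)(C)C | intermediate
26 | bis anti aldol adduct, both acyl chains (2R,3S)-2-aryl-3-hydroxy-3-[4-(TBSO)-3-methoxyphenyl]propanoyl-Xc | COc1cc([C@@H](O)[C@H](C(=O)N2[C@@H](Cc3ccccc3)COC2=O)c2cc(C[C@@H]3C(=O)OC[C@H]3Cc3cc(OC)c(OCc4ccccc4)c(c3)[C@@H](C(=O)N3[C@@H](Cc4ccccc4)COC3=O)[C@H](O)c3ccc(O[Si](C)(C)C(C)(C)C)c(OC)c3)cc(OC)c2O[Si](C)(C)C(C)(C)C)ccc1O[Si](C)(C)C(C)(C)C | intermediate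
27 | tetraol, both arms (1S,2S)-1,3-dihydroxy-1-[4-(TBSO)-3-methoxyphenyl]propan-2-yl | COc1cc([C@@H](O)[C@H](CO)c2cc(C[C@@H]3C(=O)OC[C@H]3Cc3cc(OC)c(OCc4ccccc4)c(c3)[C@@H](CO)[C@H](O)c3ccc(O[Si](C)(C)C(C)(C)C)c(OC)c3)cc(OC)c2O[Si](C)(C)C(C)(C)C)ccc1O[Si](C)(C)C(C)(C)C | intermediate
28 | 27 with both primary alcohols as TBS ethers | COc1cc([C@@H](O)[C@H](CO[Si](C)(C)C(C)(C)C)c2cc(C[C@@H]3C(=O)OC[C@H]3Cc3cc(OC)c(OCc4ccccc4)c(c3)[C@@H](CO[Si](C)(C)C(C)(C)C)[C@H](O)c3ccc(O[Si](C)(C)C(C)(C)C)c(OC)c3)cc(OC)c2O[Si](C)(C)C(C)(C)C)ccc1O[Si](C)(C)C(C)(C)C | intermediate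
29 | 28 with the ring B phenol free | COc1cc([C@@H](O)[C@H](CO[Si](C)(C)C(C)(C)C)c2cc(C[C@@H]3C(=O)OC[C@H]3Cc3cc(OC)c(O)c(c3)[C@@H](CO[Si](C)(C)C(C)(C)C)[C@H](O)c3ccc(O[Si](C)(C)C(C)(C)C)c(OC)c3)cc(OC)c2O[Si](C)(C)C(C)(C)C)ccc1O[Si](C)(C)C(C)(C)C | intermediate
30 | penta-TBS ether of the target: (2R,3S)-trans-dihydrobenzofuran, open arm 1S,2S, lactone 3S,4S | COc1cc([C@@H](O)[C@H](CO[Si](C)(C)C(C)(C)C)c2cc(C[C@@H]3C(=O)OC[C@H]3Cc3cc(OC)c4c(c3)[C@@H](CO[Si](C)(C)C(C)(C)C)[C@H](c3ccc(O[Si](C)(C)C(C)(C)C)c(OC)c3)O4)cc(OC)c2O[Si](C)(C)C(C)(C)C)ccc1O[Si](C)(C)C(C)(C)C | intermediate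
31 | CNP0186558.3 | COc1cc([C@@H](O)[C@H](CO)c2cc(C[C@@H]3C(=O)OC[C@H]3Cc3cc(OC)c4c(c3)[C@@H](CO)[C@H](c3ccc(O)c(OC)c3)O4)cc(OC)c2O)ccc1O | target

**Total step count:** 23
**Longest linear sequence:** 18 steps (steps 1–5, 10–16, 18–23)

**Steps most likely to fail**

1. Step 18 (double anti aldol). The second imide may lag behind the first so that half-reacted material accumulates. The crowded, ortho-substituted arylacetyl enolates may add with poor anti or facial selectivity. Aldolate that is silylated too slowly may revert.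

The fallback gives up the chelated oxazolidinone enolate for the non-chelated magnesium enolate of an N-acyl thiazolidinethione. This is a different auxiliary class with the opposite facial bias, so the (R)-antipode is needed, and its acyl–nitrogen bond is much easier to cleave.

The fallback sets out from diacid 21. Coupling (EDC·HCl, DMAP, CH2Cl2) with two equivalents of commercial (R)-4-benzyl-1,3-thiazolidine-2-thione should give the bis(N-arylacetyl thiazolidinethione) F1. MgBr2·OEt2 (cat.), Et3N, Me3SiCl and 24 in EtOAc should give the bis(trimethylsilyl ether) F2, and acidic methanol the bis anti aldol adduct F3 with the same 2R,3S arms. NaBH4 in THF–EtOH at 0 °C then removes both auxiliaries and the route is rejoined at tetraol 27.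

2. Step 22 (Mitsunobu closure). The phosphonium reagent may engage the free carbinol of the ring C arm. The electron-rich benzylic oxyphosphonium ions may ionise or eliminate. Intermolecular etherification may compete with ring closure.

The fallback replaces the SN2 dehydration by an acid-induced SN1 closure under trans control, with the ring C diol tied up in a ring. It sets out from tetraol 27. 2,2-Dimethoxypropane and pyridinium p-toluenesulfonate should give the bis(acetonide) F4, two trans-4,5-diaryl-1,3-dioxanes, and H2 with Pd/C the free ring B phenol F5.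

BF3·OEt2 in CH2Cl2 at −40 °C should ionise the benzylic C–O bonds. In the ring B arm the phenol captures the cation anti to the C3 substituent and acetone is lost, giving the trans-dihydrobenzofuran mono-acetonide F6. In the ring C arm the cation can only re-close to the more stable trans dioxane, which is the original one. Aqueous HF in MeCN then removes the acetonide and the three aryl silyl ethers in one operation, and the route is rejoined at target 31.

3. Step 19 (double reductive auxiliary removal). Hydride may attack the ring carbonyl group of the hindered auxiliaries. The aldolates may fragment by retro-aldol in the basic medium. The lactone may be reduced slowly, or a silyl group may migrate from the ring C phenol.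

The fallback first exchanges the bulky imide for a slim, more electrophilic acyl donor. It sets out from 26. LiSEt (from EtSH and n-BuLi) in THF at 0 °C attacks only the exocyclic carbonyl groups and should give the bis(S-ethyl thioester) F7. NaBH4 in EtOH at 0 °C reduces thioesters in preference to the lactone, and the route is rejoined at tetraol 27.

**Further compounds**
F1 | step 18 | analogue of 23 carrying two (4R)-4-benzyl-2-thioxo-1,3-thiazolidin-3-yl groups in place of Xc | S=C1SC[C@@H](Cc2ccccc2)N1C(=O)Cc1cc(C[C@@H]2C(=O)OC[C@H]2Cc2cc(OC)c(OCc3ccccc3)c(CC(=O)N3[C@H](Cc4ccccc4)CSC3=S)c2)cc(OC)c1O[Si](C)(C)C(C)(C)C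
F2 | step 18 | bis(trimethylsilyl ether) of F3, both acyl chains 2R,3S | COc1cc([C@@H](O[Si](C)(C)C)[C@H](C(=O)N2[C@H](Cc3ccccc3)CSC2=S)c2cc(C[C@@H]3C(=O)OC[C@H]3Cc3cc(OC)c(OCc4ccccc4)c(c3)[C@@H](C(=O)N3[C@H](Cc4ccccc4)CSC3=S)[C@H](O[Si](C)(C)C)c3ccc(O[Si](C)(C)C(C)(C)C)c(OC)c3)cc(OC)c2O[Si](C)(C)C(C)(C)C)ccc1O[Si](C)(C)C(C)(C)C
F3 | step 18 | bis anti aldol adduct of F1 with 24, both acyl chains 2R,3S | COc1cc([C@@H](O)[C@H](C(=O)N2[C@H](Cc3ccccc3)CSC2=S)c2cc(C[C@@H]3C(=O)OC[C@H]3Cc3cc(OC)c(OCc4ccccc4)c(c3)[C@@H](C(=O)N3[C@H](Cc4ccccc4)CSC3=S)[C@H](O)c3ccc(O[Si](C)(C)C(C)(C)C)c(OC)c3)cc(OC)c2O[Si](C)(C)C(C)(C)C)ccc1O[Si](C)(C)C(C)(C)C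
F4 | step 22 | bis(acetonide) of 27, two trans-4,5-diaryl-2,2-dimethyl-1,3-dioxanes | COc1cc([C@H]5OC(C)(C)OC[C@@H]5c2cc(C[C@@H]3C(=O)OC[C@H]3Cc3cc(OC)c(OCc4ccccc4)c(c3)[C@H]6COC(C)(C)O[C@@H]6c3ccc(O[Si](C)(C)C(C)(C)C)c(OC)c3)cc(OC)c2O[Si](C)(C)C(C)(C)C)ccc1O[Si](C)(C)C(C)(C)C
F5 | step 22 | F4 with the ring B phenol free | COc1cc([C@H]5OC(C)(C)OC[C@@H]5c2cc(C[C@@H]3C(=O)OC[C@H]3Cc3cc(OC)c(O)c(c3)[C@H]6COC(C)(C)O[C@@H]6c3ccc(O[Si](C)(C)C(C)(C)C)c(OC)c3)cc(OC)c2O[Si](C)(C)C(C)(C)C)ccc1O[Si](C)(C)C(C)(C)C
F6 | step 22 | (2R,3S)-trans-dihydrobenzofuran with free 3-CH2OH, ring C arm as acetonide, three aryl TBS ethers | COc1cc([C@H]5OC(C)(C)OC[C@@H]5c2cc(C[C@@H]3C(=O)OC[C@H]3Cc3cc(OC)c4c(c3)[C@@H](CO)[C@H](c3ccc(O[Si](C)(C)C(C)(C)C)c(OC)c3)O4)cc(OC)c2O[Si](C)(C)C(C)(C)C)ccc1O[Si](C)(C)C(C)(C)C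
F7 | step 19 | bis(S-ethyl thioester) analogue of 26, both acyl chains 2R,3S | COc1cc([C@@H](O)[C@H](C(=O)SCC)c2cc(C[C@@H]3C(=O)OC[C@H]3Cc3cc(OC)c(OCc4ccccc4)c(c3)[C@@H](C(=O)SCC)[C@H](O)c3ccc(O[Si](C)(C)C(C)(C)C)c(OC)c3)cc(OC)c2O[Si](C)(C)C(C)(C)C)ccc1O[Si](C)(C)C(C)(C)C
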